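# Proposed total synthesis of (all-E)-(2R,3R,2'R,3'R)-β,β-carotene-2,3,2',3'-tetrol 3'-(hydrogen sulfate) (CNP0229621.3)

Carotenoid numbering is used for the target and the polyene intermediates (ring C1–C6, chain C7–C15, primes for the sulfated half). Ring building blocks carry their own systematic locants. Compound numbers are those of the list after the steps.

## The problem

The target 21 is an all-E C40 carotenoid with two identical (2R,3R)-2,3-dihydroxy-β end rings, one of which carries a hydrogen sulfate on O3'. The C7–C7' polyene is a standard isoprenoid chain; it is not the hard part, but it makes every late intermediate sensitive to light, oxygen and acid. The hard part is the end ring: a cyclohexene with a tetrasubstituted C5=C6 bond, a quaternary C1 (gem-dimethyl) and a trans-diol at neopentyl C2 and at C3. This ring is needed twice in the same absolute configuration. The two rings are too far apart to control each other, so each must be set by reagent control. Within one ring, C2 can control C3 if the C3–O bond is made by anti opening of a 2,3-epoxide. The second problem is differentiation: O3' must be told from O3 of the other ring and from O2' of its own ring. The sulfate half-ester does not survive acid, so it has to enter after the last acidic operation. The feature that opens the route is that ring atoms C1–C6, with the C5 methyl, one C1 methyl and the sp2 carbon C6, are the skeleton of 2,6-dimethylphenol (C6 = phenol C1, C5 = phenol C2, C1 = phenol C6, C2/C3 = phenol C5/C4, C4 = phenol C3). C-methylation at a methyl-bearing ortho carbon therefore dearomatizes the phenol to a dienone that has the quaternary carbon, a carbonyl at the chain-bearing carbon, and one cis olefin exactly where the diol must go.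

## Retrosynthesis

**Sulfate proton and C11'=C12'.** The target 21 is the protonated form of its sodium salt 20, the stable storage form. Salt 20 is cut at C11'=C12' into the C25 aldehyde 17 (free-diol half) and the C15 phosphonium sulfate inner salt 18 (sulfated half). This cut is preferred over the central C15=C15' bond, which would need two different C20 halves with longer chains. The forward Wittig must tolerate two free diols and a sulfate anion. Its Z isomer at the hindered 11' position converges thermally to E.

**C11=C12 and the S–O bond: one building block for both halves.** Aldehyde 17 is cut at C11=C12 into the C15 phosphonium bromide 14 and the commercial C10 dialdehyde 15. Inner salt 18 is cut at its S–O bond and is also made from 14. The near-C2 symmetry of the target is thus used without a statistical step on C40 material. The sulfate is placed on a cheap C15 salt, where only O3 has to be distinguished from the neopentyl O2, and after the acidic phosphonium formation.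

**C6–C7.** Salt 14 comes from the bis-silylated C15 dienol 13 (C–P bond formation with loss of the silyl groups). Dienol 13 is cut between ring C6 and chain C7 into the ring triflate 8 and the dienyl boronate 12, which is one hydroboration from the commercial enynol 9. The forward Suzuki–Miyaura coupling joins a hindered tetrasubstituted triflate to a C6 diene with both olefin geometries already fixed.

**Ring functional groups.** Triflate 8 arises from enone 6 by conjugate reduction and enolate triflation. This turns the enone β-carbon into the C4 methylene and fixes the C5=C6 olefin regiospecifically, since the other α-carbon is quaternary. Enone 6 is the bis-silyl ether of trans-diol 5. Diol 5 arises by anti hydrolysis of vinyl epoxide 4 at its allylic carbon. Epoxide 4 comes from dienone 3 by catalytic enantioselective epoxidation of the distal cis olefin, which has the substitution pattern of a 2,2-dimethylchromene (conjugating group on one side, quaternary carbon on the other).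

**Dearomatization.** Dienone 3 is cut at one of its geminal C–CH3 bonds to 2,6-dimethylphenol 1 and iodomethane. The precursor is a flat commodity arene; the product holds all nine carbons of the end group at the right oxidation pattern.

## Roads not taken

Alternative 1: The most obvious route follows the industrial 3-hydroxy end-group chemistry. The cut is the C2–O bond, made by α-hydroxylation (Rubottom oxidation) of 4-oxoisophorone A1 at C5 to hydroxy-enedione A2. Reduction of the olefin and of the C4 ketone would give dihydroxy ketone A3, followed by acetylide addition to the hindered C1 ketone, dehydration and alkyne reduction. The new carbinol in A2 is α to a ketone, so it is formed without reliable absolute control and is epimerizable. Two further reductions each need diastereocontrol that is only validated for the 3-hydroxy series. The chain attachment costs three steps where the chosen route needs one coupling.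

Alternative 2: Cut the S–O bond last. A double Wittig reaction of two equivalents of 14 with 15 gives the C2-symmetric tetrol A4 (nostoxanthin), which is then treated with one equivalent of a sulfating agent. O3 and O3' are related by the C2 axis, so no reagent can tell them apart. The result is a statistical mixture of unsulfated, mono- and disulfated material at the most valuable and most fragile stage. The chosen plan makes the same distinction on the C15 salt before the halves are joined.

Alternative 3: Cut the C3'–O bond of the sulfated ring by opening epoxide 4 with tetrabutylammonium hydrogen sulfate to the hydroxy sulfate A5. This sets the trans relationship and the O3' position of the sulfate in one step. The sulfate monoester would then have to survive hydride, palladium with aqueous base, and above all phosphonium formation in acidic methanol, which are solvolytic desulfation conditions. The sulfated ring would also need its own linear sequence, so the shared intermediate 14 would be lost.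

Key step: step 1

**Assumptions**
- The hydrogen sulfate is made, purified and stored as its sodium salt 20; the neutral acid 21 of the given structure is released from it in the cold in the last step.
- The facial sense of the epoxidation in step 2 is assigned by analogy with 2,2-dimethyl-2H-chromenes; should it prove opposite, the enantiomeric catalyst is used.
- Enynol 9 and dialdehyde 15 are taken as catalogue compounds (industrial carotenoid building blocks).
- All polyene operations (steps 7–12) are run under argon in subdued light.

## Route

Step 1
Reactants: 1 2,6-dimethylphenol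
Product: 3 2,6,6-trimethylcyclohexa-2,4-dien-1-one, via lithium 2,6-dimethylphenoxide 2 (not isolated)
Conditions: n-BuLi, toluene, 0 °C; MeI (excess), sealed vessel, 130 °C
Reagents that add atoms: iodomethane CI; n-butyllithium [Li]CCCC (lithium of 2 only)
Why: Alkylative dearomatization of a phenoxide (ortho-C-alkylation of a 2,6-disubstituted phenolate, the classical entry to 6,6-disubstituted cyclohexa-2,4-dienones). In toluene the lithium phenoxide 2 exists as tight O–Li aggregates, so the oxygen is shielded and iodomethane is attacked in an SN2 step by the ortho carbon next to the Li–O centre. Because this carbon already carries a methyl group, the cyclohexadienone cannot tautomerize back to a phenol and the blocked dienone 3 results. No ring is closed and no stereocentre is formed; the step creates the quaternary carbon (future C1 with both geminal methyls) and with it the whole C9 skeleton of the end group: C=O at the future C6, the enone olefin that later becomes C5=C6, and an isolated cis olefin at the future C3–C2. The selectivity needed is ortho-carbon attack over oxygen and para-carbon attack; the two ortho positions are equivalent, the non-polar medium and lithium counter-ion favour carbon, para attack only returns a phenol (removed with unreacted 1 by base extraction), and the O-methyl ether is removed by distillation. The dienone is kept cold and dark and used promptly, to avoid [4+2] dimerization and photochemical ring opening.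

Step 2
Reactants: 3 2,6,6-trimethylcyclohexa-2,4-dien-1-one
Product: 4 (4S,5R)-4,5-epoxy-2,6,6-trimethylcyclohex-2-en-1-one [(1R,6S)-2,2,4-trimethyl-7-oxabicyclo[4.1.0]hept-4-en-3-one]
Conditions: (S,S)-Jacobsen Mn(salen)Cl (cat.), mCPBA, NMO, CH2Cl2, −78 °C
Reagents that add atoms: 3-chloroperoxybenzoic acid OOC(=O)c1cccc(Cl)c1
Why: Jacobsen–Katsuki epoxidation; the oxo-manganese species attacks the only cis-disubstituted, conjugated and least electron-poor olefin C4=C5, which is flanked by a vinyl group and a quaternary carbon as in 2,2-dimethylchromenes, the best substrates of this catalyst. Both new stereocentres are set by the catalyst (reagent control) and are necessarily cis; anhydrous low-temperature conditions avoid nucleophilic epoxidation of the enone.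

Step 3
Reactants: 4 (4S,5R)-4,5-epoxy-2,6,6-trimethylcyclohex-2-en-1-one
Product: 5 (4R,5R)-4,5-dihydroxy-2,6,6-trimethylcyclohex-2-en-1-one
Conditions: HClO4 (cat.), THF/H2O, 0 °C to rt
Reagents that add atoms: water O
Why: Acid-catalysed anti hydrolysis of a vinyl epoxide; water attacks allylic C4 with inversion, while C5, shielded by the adjacent gem-dimethyl carbon, keeps its C–O bond, so the trans-(4R,5R)-diol forms and the enantiopurity of 4 is carried over. A free cation at C4 (which would erode the trans selectivity) is disfavoured because C4 is conjugated with an electron-poor enone.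

Step 4
Reactants: 5 (4R,5R)-4,5-dihydroxy-2,6,6-trimethylcyclohex-2-en-1-one
Product: 6 (4R,5R)-2,6,6-trimethyl-4,5-bis(triethylsilyloxy)cyclohex-2-en-1-one
Conditions: TESOTf, 2,6-lutidine, CH2Cl2, −78 to 0 °C
Reagents that add atoms: triethylsilyl trifluoromethanesulfonate CC[Si](CC)(CC)OS(=O)(=O)C(F)(F)F
Why: Silylation with a silyl triflate and a hindered base, standard for hindered secondary alcohols; it protects the diol from hydride and from γ-hydroxy-enone isomerization and retro-aldol cleavage. Triethylsilyl is chosen because it falls off by itself in step 8.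

Step 5
Reactants: 6 (4R,5R)-2,6,6-trimethyl-4,5-bis(triethylsilyloxy)cyclohex-2-en-1-one
Product: 8 (4R,5R)-2,6,6-trimethyl-4,5-bis(triethylsilyloxy)cyclohex-1-en-1-yl trifluoromethanesulfonate, via lithium enolate 7 (not isolated)
Conditions: L-Selectride, THF, −78 °C; then PhNTf2, −78 to 0 °C
Reagents that add atoms: N-phenylbis(trifluoromethanesulfonimide) O=S(=O)(N(c1ccccc1)S(=O)(=O)C(F)(F)F)C(F)(F)F; L-Selectride [Li+].CCC(C)[BH-](C(C)CC)C(C)CC (hydride; lithium of 7)
Why: Conjugate hydride reduction with enolate trapping as the vinyl triflate; the bulky borohydride adds to the unsubstituted β-carbon of an enone whose carbonyl is shielded by the gem-dimethyl and methyl-bearing neighbours. Enolate 7 is regiodefined and cannot eliminate the C5 oxygen because C6 bears no hydrogen; the stereocentres are untouched.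

Step 6
Reactants: 9 (2E)-3-methylpent-2-en-4-yn-1-ol
Product: 12 (2E,4E)-3-methyl-5-(4,4,5,5-tetramethyl-1,3,2-dioxaborolan-2-yl)penta-2,4-dien-1-ol, via O-boryl enynol 10 (not isolated), via O-boryl dienylboronate 11 (not isolated)
Conditions: HBpin (2.2 equiv), Cp2Zr(H)Cl (cat.), Et3N (cat.), CH2Cl2, rt; aq. NH4Cl
Reagents that add atoms: pinacolborane CC1(C)OBOC1(C)C
Why: Zirconium-catalysed syn hydroboration of a terminal alkyne with pinacolborane; the first equivalent caps the hydroxyl as a borate with loss of hydrogen, the second adds B–H anti-Markovnikov to give the E-alkenylboronate. The existing E olefin is untouched and aqueous work-up frees the alcohol.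

Step 7
Reactants: 8 (4R,5R)-2,6,6-trimethyl-4,5-bis(triethylsilyloxy)cyclohex-1-en-1-yl trifluoromethanesulfonate; 12 (2E,4E)-3-methyl-5-(4,4,5,5-tetramethyl-1,3,2-dioxaborolan-2-yl)penta-2,4-dien-1-ol
Product: 13 (2E,4E)-3-methyl-5-[(4R,5R)-2,6,6-trimethyl-4,5-bis(triethylsilyloxy)cyclohex-1-en-1-yl]penta-2,4-dien-1-ol
Conditions: Pd(OAc)2/SPhos (cat.), K3PO4, THF/H2O, 40 °C
Reagents that add atoms: none
Why: Suzuki–Miyaura coupling of a vinyl triflate with an alkenylboronate, with retention of both olefin geometries; a dialkylbiarylphosphine ligand is specified because the triflate is tetrasubstituted and flanked by a quaternary carbon.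

Step 8
Reactants: 13 (2E,4E)-3-methyl-5-[(4R,5R)-2,6,6-trimethyl-4,5-bis(triethylsilyloxy)cyclohex-1-en-1-yl]penta-2,4-dien-1-ol
Product: 14 [(2E,4E)-5-[(4R,5R)-4,5-dihydroxy-2,6,6-trimethylcyclohex-1-en-1-yl]-3-methylpenta-2,4-dien-1-yl]triphenylphosphonium bromide
Conditions: Ph3P·HBr, MeOH, rt; crystallization
Reagents that add atoms: triphenylphosphine hydrobromide [Br-].c1ccc(cc1)[PH+](c1ccccc1)c1ccccc1
Why: Phosphonium salt formation from a dienylic alcohol with triphenylphosphine hydrobromide, the standard preparation of C15 Wittig salts; the delocalized cation is captured irreversibly by the phosphine at its primary terminus, whereas any internal capture by a ring oxygen is reversible. The acidic methanol also cleaves both triethylsilyl ethers, and crystallization should give the (2E,4E) salt and a chance to upgrade enantiopurity.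

Step 9
Reactants: 14 [(2E,4E)-5-[(4R,5R)-4,5-dihydroxy-2,6,6-trimethylcyclohex-1-en-1-yl]-3-methylpenta-2,4-dien-1-yl]triphenylphosphonium bromide; 15 (2E,4E,6E)-2,7-dimethylocta-2,4,6-trienedial
Product: 17 (2E,4E,6E,8E,10E,12E)-13-[(4R,5R)-4,5-dihydroxy-2,6,6-trimethylcyclohex-1-en-1-yl]-2,7,11-trimethyltrideca-2,4,6,8,10,12-hexaenal, via phosphonium ylide 16 (not isolated)
Conditions: 15 (3 equiv), NaOMe, CH2Cl2/MeOH, 0 °C to rt; then EtOH, 75 °C, dark
Reagents that add atoms: none
Why: Wittig olefination; an excess of the symmetrical dialdehyde and slow generation of ylide 16 should stop the reaction at mono-olefination. C11=C12 forms as an E/Z mixture, and the sterically congested 11Z isomer converges to E on heating.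

Step 10
Reactants: 14 [(2E,4E)-5-[(4R,5R)-4,5-dihydroxy-2,6,6-trimethylcyclohex-1-en-1-yl]-3-methylpenta-2,4-dien-1-yl]triphenylphosphonium bromide
Product: 18 [(2E,4E)-5-[(4R,5R)-5-hydroxy-2,6,6-trimethyl-4-(sulfonatooxy)cyclohex-1-en-1-yl]-3-methylpenta-2,4-dien-1-yl]triphenylphosphonium (inner salt)
Conditions: SO3·pyridine (1.2 equiv), DMF/pyridine, 0 °C to rt
Reagents that add atoms: sulfur trioxide–pyridine complex [O-]S(=O)(=O)[n+]1ccccc1
Why: O-sulfonation of an alcohol with sulfur trioxide–pyridine; the ring C4 hydroxyl (carotenoid O3, next to a methylene) should react in preference to the C5 hydroxyl (O2), which is neopentyl-like beside the gem-dimethyl carbon. No stereocentre is affected, and bromide leaves as pyridinium bromide so that the product is a neutral inner salt.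

Step 11
Reactants: 17 (2E,4E,6E,8E,10E,12E)-13-[(4R,5R)-4,5-dihydroxy-2,6,6-trimethylcyclohex-1-en-1-yl]-2,7,11-trimethyltrideca-2,4,6,8,10,12-hexaenal; 18 [(2E,4E)-5-[(4R,5R)-5-hydroxy-2,6,6-trimethyl-4-(sulfonatooxy)cyclohex-1-en-1-yl]-3-methylpenta-2,4-dien-1-yl]triphenylphosphonium (inner salt)
Product: 20 sodium (all-E)-(2R,3R,2'R,3'R)-2,3,2'-trihydroxy-β,β-caroten-3'-yl sulfate, via sulfated ylide sodium salt 19 (not isolated)
Conditions: NaOMe, CH2Cl2/MeOH, 0 °C to rt; then EtOH, 70 °C, dark, Ar; C18 chromatography
Reagents that add atoms: sodium methoxide [Na+].[O-]C (sodium of 19 and 20)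
Why: Wittig olefination forming C11'=C12'; the sulfate monoester anion is inert to methoxide and to the ylide, and the free diols need no protection. The hindered 11'Z isomer converges thermally to all-E, and none of the four stereocentres is touched.

Step 12
Reactants: 20 sodium (all-E)-(2R,3R,2'R,3'R)-2,3,2'-trihydroxy-β,β-caroten-3'-yl sulfate
Product: 21 (all-E)-(2R,3R,2'R,3'R)-2,3,2'-trihydroxy-β,β-caroten-3'-yl hydrogen sulfate (target)
Conditions: HCl (1.0 equiv, in MeOH), −20 °C, dark; NaCl and solvent removed at once in the cold
Reagents that add atoms: none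
Why: Simple proton transfer to the sulfate anion; nothing else changes. The free acid can solvolyse itself and protonate the polyene, so it is released only immediately before use.

## Compound list

1 | 2,6-dimethylphenol | Cc1cccc(C)c1O | starting material
2 | lithium 2,6-dimethylphenoxide (not isolated) | [Li+].[O-]c1c(C)cccc1C | intermediate
3 | 2,6,6-trimethylcyclohexa-2,4-dien-1-one | CC1=CC=CC(C)(C)C1=O | intermediate
4 | (4S,5R)-4,5-epoxy-2,6,6-trimethylcyclohex-2-en-1-one [(1R,6S)-2,2,4-trimethyl-7-oxabicyclo[4.1.0]hept-4-en-3-one] | O=C1C(C)=C[C@@H]2O[C@@H]2C1(C)C | intermediate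
5 | (4R,5R)-4,5-dihydroxy-2,6,6-trimethylcyclohex-2-en-1-one | O=C1C(C)=C[C@@H](O)[C@H](O)C1(C)C | intermediate
6 | (4R,5R)-2,6,6-trimethyl-4,5-bis(triethylsilyloxy)cyclohex-2-en-1-one | O=C1C(C)=C[C@@H](O[Si](CC)(CC)CC)[C@H](O[Si](CC)(CC)CC)C1(C)C | intermediate
7 | lithium (4R,5R)-2,6,6-trimethyl-4,5-bis(triethylsilyloxy)cyclohex-1-en-1-olate (not isolated) | [Li+].[O-]C1=C(C)C[C@@H](O[Si](CC)(CC)CC)[C@H](O[Si](CC)(CC)CC)C1(C)C | intermediate
8 | (4R,5R)-2,6,6-trimethyl-4,5-bis(triethylsilyloxy)cyclohex-1-en-1-yl trifluoromethanesulfonate | O=S(=O)(OC1=C(C)C[C@@H](O[Si](CC)(CC)CC)[C@H](O[Si](CC)(CC)CC)C1(C)C)C(F)(F)F | intermediate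
9 | (2E)-3-methylpent-2-en-4-yn-1-ol | OC/C=C(C)/C#C | starting material
10 | 4,4,5,5-tetramethyl-2-{[(2E)-3-methylpent-2-en-4-yn-1-yl]oxy}-1,3,2-dioxaborolane (not isolated) | CC1(C)OB(OC/C=C(C)/C#C)OC1(C)C | intermediate
11 | O-(pinacolboryl) ether of 12 (not isolated) | CC1(C)OB(OC/C=C(C)/C=C/B2OC(C)(C)C(C)(C)O2)OC1(C)C | intermediate
12 | (2E,4E)-3-methyl-5-(4,4,5,5-tetramethyl-1,3,2-dioxaborolan-2-yl)penta-2,4-dien-1-ol | OC/C=C(C)/C=C/B1OC(C)(C)C(C)(C)O1 | intermediate
13 | (2E,4E)-3-methyl-5-[(4R,5R)-2,6,6-trimethyl-4,5-bis(triethylsilyloxy)cyclohex-1-en-1-yl]penta-2,4-dien-1-ol | OC/C=C(C)/C=C/C1=C(C)C[C@@H](O[Si](CC)(CC)CC)[C@H](O[Si](CC)(CC)CC)C1(C)C | intermediate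
14 | [(2E,4E)-5-[(4R,5R)-4,5-dihydroxy-2,6,6-trimethylcyclohex-1-en-1-yl]-3-methylpenta-2,4-dien-1-yl]triphenylphosphonium bromide | [Br-].c1ccccc1[P+](c1ccccc1)(c1ccccc1)C/C=C(C)/C=C/C1=C(C)C[C@@H](O)[C@H](O)C1(C)C | intermediate
15 | (2E,4E,6E)-2,7-dimethylocta-2,4,6-trienedial | O=C/C(C)=C/C=C/C=C(C)/C=O | starting material
16 | ylide of 14 (not isolated) | c1ccccc1[P+](c1ccccc1)(c1ccccc1)[CH-]/C=C(C)/C=C/C1=C(C)C[C@@H](O)[C@H](O)C1(C)C | intermediate
17 | (2E,4E,6E,8E,10E,12E)-13-[(4R,5R)-4,5-dihydroxy-2,6,6-trimethylcyclohex-1-en-1-yl]-2,7,11-trimethyltrideca-2,4,6,8,10,12-hexaenal [(2R,3R)-2,3-dihydroxy-12'-apo-β-caroten-12'-al] | O=C/C(C)=C/C=C/C=C(C)/C=C/C=C(C)/C=C/C1=C(C)C[C@@H](O)[C@H](O)C1(C)C | intermediate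
18 | [(2E,4E)-5-[(4R,5R)-5-hydroxy-2,6,6-trimethyl-4-(sulfonatooxy)cyclohex-1-en-1-yl]-3-methylpenta-2,4-dien-1-yl]triphenylphosphonium, inner salt | c1ccccc1[P+](c1ccccc1)(c1ccccc1)C/C=C(C)/C=C/C1=C(C)C[C@@H](OS(=O)(=O)[O-])[C@H](O)C1(C)C | intermediate
19 | ylide of 18, sodium salt (not isolated) | [Na+].c1ccccc1[P+](c1ccccc1)(c1ccccc1)[CH-]/C=C(C)/C=C/C1=C(C)C[C@@H](OS(=O)(=O)[O-])[C@H](O)C1(C)C | intermediate
20 | sodium (all-E)-(2R,3R,2'R,3'R)-2,3,2'-trihydroxy-β,β-caroten-3'-yl sulfate | [Na+].CC1=C(/C=C/C(C)=C/C=C/C(C)=C/C=C/C=C(C)/C=C/C=C(C)/C=C/C2=C(C)C[C@@H](OS(=O)(=O)[O-])[C@H](O)C2(C)C)C(C)(C)[C@@H](O)[C@H](O)C1 | intermediate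
21 | (all-E)-(2R,3R,2'R,3'R)-2,3,2'-trihydroxy-β,β-caroten-3'-yl hydrogen sulfate | CC1=C(/C=C/C(C)=C/C=C/C(C)=C/C=C/C=C(C)/C=C/C=C(C)/C=C/C2=C(C)C[C@@H](OS(=O)(=O)O)[C@H](O)C2(C)C)C(C)(C)[C@@H](O)[C@H](O)C1 | target

## Step count and least certain steps

Total: 12 steps. Longest linear sequence: 10 steps (1, 2, 3, 4, 5, 7, 8, 9 or 10, 11, 12) from 2,6-dimethylphenol; step 6 is a one-step side branch.

**Step 1 (key step).** The ambident phenoxide may react mainly at oxygen or at the para carbon instead of the methyl-bearing ortho carbon, because iodomethane is a hard, unhindered electrophile. The dienone may also be lost by Diels–Alder dimerization during isolation. The fallback sets out from 1 and gives up dearomatization. Hydrogenation of 1 over palladium gives 2,6-dimethylcyclohexanone F1. Enolate methylation (LDA, MeI) gives 2,2,6-trimethylcyclohexanone F2. Dehydrogenation with IBX at the only enolizable side gives 2,6,6-trimethylcyclohex-2-en-1-one F3. γ-Deprotonation and silylation (LDA, TMSCl; the α'-carbon has no hydrogen) give the silyl dienol ether F4. Saegusa–Ito oxidation with Pd(OAc)2 returns to the route at 3.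

**Step 2.** Oxygen transfer to the distal olefin of an electron-poor dienone may be slow, and the enantioface discrimination may fall short of that seen with chromenes. Any shortfall reappears as a meso-type C40 diastereomer after the two halves are joined. The fallback sets out from 3 and replaces catalyst control by resolution. Uncatalysed epoxidation with mCPBA or dimethyldioxirane gives the racemic epoxide F5. Hydrolysis as in step 3 gives the racemic trans-diol F6. Lipase-catalysed acylation with vinyl acetate at the less hindered C4 hydroxyl resolves F6. The (4R,5R) material is collected either directly as the unreacted diol or, if it is the faster-reacting antipode, as its 4-O-acetate F7, which is cleaved with K2CO3 in methanol. The fallback returns at 5.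

**Step 7.** Oxidative addition and transmetalation at a tetrasubstituted triflate next to a quaternary carbon may be slow enough for protodeboronation of the dienylboronate or hydrolysis of the triflate to take over. The fallback sets out from 8 and 9 and uses a sterically undemanding sp partner. Sonogashira coupling of 8 with 9 (Pd(PPh3)4, CuI, amine) gives the 7,8-didehydro C15 enynol F8. Hydroxyl-directed trans-hydroalumination of F8 with Red-Al gives the 7E olefin and returns at 13.

**Step 10.** Sulfation may also occur at the neopentyl O2, or twice, if the steric difference between the two hydroxyls is smaller than expected. The fallback sets out from 14 and activates the diol instead of relying on sterics alone. Treatment with dibutyltin oxide gives the 2,3-O-dibutylstannylene acetal of 14, F9. Its reaction with SO3·NMe3 is directed to the less hindered tin-bound oxygen and returns at 18.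

**Step 11.** The zwitterionic ylide may be poorly soluble or sluggish toward the long conjugated aldehyde, and separating an anionic polyene from triphenylphosphine oxide may be troublesome. The fallback sets out from 17 and moves the sulfate from the ylide partner to the aldehyde partner. Sulfation of 17 with SO3·pyridine at the same less hindered hydroxyl, followed by NaHCO3, gives the 3-O-sulfate of aldehyde 17 as its sodium salt F10. Wittig reaction of F10 with the ordinary ylide from 14 (NaOMe) and thermal equilibration return at 20; the same compound results because the two halves of the skeleton are identical.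

## Further compounds

F1 | step 1 | 2,6-dimethylcyclohexanone (cis/trans mixture) | CC1CCCC(C)C1=O
F2 | step 1 | 2,2,6-trimethylcyclohexanone (racemic) | CC1CCCC(C)(C)C1=O
F3 | step 1 | 2,6,6-trimethylcyclohex-2-en-1-one | CC1=CCCC(C)(C)C1=O
F4 | step 1 | trimethyl[(2,6,6-trimethylcyclohexa-1,3-dien-1-yl)oxy]silane | C[Si](C)(C)OC1=C(C)C=CCC1(C)C
F5 | step 2 | racemic cis-fused 4,5-epoxy-2,6,6-trimethylcyclohex-2-en-1-one | O=C1C(C)=CC2OC2C1(C)C
F6 | step 2 | racemic trans-4,5-dihydroxy-2,6,6-trimethylcyclohex-2-en-1-one (one enantiomer drawn) | O=C1C(C)=C[C@@H](O)[C@H](O)C1(C)C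
F7 | step 2 | (1R,6R)-6-hydroxy-3,5,5-trimethyl-4-oxocyclohex-2-en-1-yl acetate (4-O-acetate of 5) | O=C1C(C)=C[C@@H](OC(C)=O)[C@H](O)C1(C)C
F8 | step 7 | (2E)-3-methyl-5-[(4R,5R)-2,6,6-trimethyl-4,5-bis(triethylsilyloxy)cyclohex-1-en-1-yl]pent-2-en-4-yn-1-ol | OC/C=C(C)/C#CC1=C(C)C[C@@H](O[Si](CC)(CC)CC)[C@H](O[Si](CC)(CC)CC)C1(C)C
F9 | step 10 | 2,3-O-dibutylstannylene acetal of 14 (trans-fused dioxastannolane on ring C4/C5, phosphonium bromide) | [Br-].c1ccccc1[P+](c1ccccc1)(c1ccccc1)C/C=C(C)/C=C/C1=C(C)C[C@H]3O[Sn](CCCC)(CCCC)O[C@@H]3C1(C)C
F10 | step 11 | sodium salt of the 3-O-sulfate of aldehyde 17 [(2R,3R)-2-hydroxy-12'-oxo-12'-apo-β-caroten-3-yl sulfate] | [Na+].O=C/C(C)=C/C=C/C=C(C)/C=C/C=C(C)/C=C/C1=C(C)C[C@@H](OS(=O)(=O)[O-])[C@H](O)C1(C)C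
A1 | alternative 1 | 2,6,6-trimethylcyclohex-2-ene-1,4-dione (4-oxoisophorone) | CC1=CC(=O)CC(C)(C)C1=O
A2 | alternative 1 | (5R)-5-hydroxy-2,6,6-trimethylcyclohex-2-ene-1,4-dione | O=C1C(C)=CC(=O)[C@H](O)C1(C)C
A3 | alternative 1 | (3R,4R,6R)-3,4-dihydroxy-2,2,6-trimethylcyclohexan-1-one | O=C1[C@H](C)C[C@@H](O)[C@H](O)C1(C)C
A4 | alternative 2 | (all-E)-(2R,3R,2'R,3'R)-β,β-carotene-2,3,2',3'-tetrol (nostoxanthin) | CC1=C(/C=C/C(C)=C/C=C/C(C)=C/C=C/C=C(C)/C=C/C=C(C)/C=C/C2=C(C)C[C@@H](O)[C@H](O)C2(C)C)C(C)(C)[C@@H](O)[C@H](O)C1
A5 | alternative 3 | tetrabutylammonium (1R,6R)-6-hydroxy-3,5,5-trimethyl-4-oxocyclohex-2-en-1-yl sulfate | O=C1C(C)=C[C@@H](OS(=O)(=O)[O-])[C@H](O)C1(C)C.CCCC[N+](CCCC)(CCCC)CCCC
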